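The vessel holds two liquids: reagent waits in the small second phase and crosses into the first, where the starting material, the protic impurity and every other species sit.

common to all: starting material 20 mM; reagent in the second phase 22.0 mM; protic impurity 20.0 mM; time 8.0 h; volume of the second phase over the first 0.25

| run | temperature |
|---|---|
| zeta | 80 °C |
| epsilon | 100 °C |
| theta | 120 °C |

    starting material + reagent in the reaction phase → target (k1 = 220 M⁻¹ h⁻¹, Ea1 = 49.0 kJ mol⁻¹)
    starting material + protic impurity → quenched substrate (k2 = 10 M⁻¹ h⁻¹, Ea2 = 70.0 kJ mol⁻¹)
    reagent in the reaction phase + target → over-reacted product (k3 = 26 M⁻¹ h⁻¹, Ea3 = 81.0 kJ mol⁻¹)
    reagent in the reaction phase ⇌ dormant form (K4 = 16, k4 = 0.056 h⁻¹, Ea4 = 117 kJ mol⁻¹, ΔH4 = −37.0 kJ mol⁻¹)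
    reagent in the reaction phase ⇌ reagent in the second phase, rate k5*([reagent in the reaction phase] - [reagent in the second phase]/K5) per volume of the first phase (K5 = 7.9, k5 = 1.4 h⁻¹)
    (constants at 80 °C)

- in the second phase: reagent in the second phase; everything else is in the first
- charges count per volume of the first phase; a concentration in a rate is the amount of a species over the volume of its own phase; every rate counts per litre of the first phase
- the list of constants is for 80 °C, to be carried to other temperatures by the activation energies and enthalpies

- which of the two there is more of at the end, zeta (over-reacted product / target)
- which of the two there is more of at the end, epsilon (over-reacted product / target)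
- which of the two there is more of at the end, theta (over-reacted product / target)
- how much target is there at the end, in percent of the starting material charged: zeta
- how much target is there at the end, in percent of the starting material charged: epsilon
- how much target is there at the end, in percent of the starting material charged: theta

- I reckon theta by hand, and I ask how long target survives among the reagent left over. Once the starting material has reacted, target is lost by a pseudo-first-order step, so I need the over-reaction constant at 120 °C and c(reagent in the reaction phase).
- I work in powers of ten. Going from 80 °C to 120 °C moves the target step by 0.738 powers, the quench by 1.05, the over-reaction by 1.22 and the dormant equilibrium by −0.557. The constants become 1200 M⁻¹ h⁻¹, 113 M⁻¹ h⁻¹, 430 M⁻¹ h⁻¹ and 4.44.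
- My first way is a race of supply. The second phase first feeds 15.6 mM h⁻¹, while the impurity removes starting material at 2.26 h⁻¹, a mean life of 0.442 h, far shorter than the run. Feed times that life puts 6.90 mM on the target route.
- Each substrate on that route finally takes two reagents, once to become target and once to over-react. The remainder spreads over the first phase, the second phase and the dormant form in the proportion 1 to 1.98 to 4.44, and the dormant form keeps pace, with a relaxation half-life of 0.175 h, far shorter than the run. So c(reagent in the reaction phase) comes to 1.11 mM.
- My second way is a race of rates. Quench and target step run level at c(reagent in the reaction phase) = 1.88 mM, and at the level just found this gives 7.41 mM on the target route. This way borrows the level, so it tests the supply argument against the rate constants and does not test the level. The two ways land close together, and the new amount returns a level of 0.969 mM, which I keep.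
- The quantity I carry is the spare-reagent half-life of target, ln(2) over the over-reaction constant times c(reagent in the reaction phase): 1.66 h.
- The run lasts 4.81 such half-lives. Counting them from the start leaves 1.32 % of the charge as target in theta, and most of the target route ends as over-reacted product.
- The forecast says target for zeta, over-reacted product for epsilon and over-reacted product for theta, with target at 54 %, 25.5 % and 2 %. Its theta figure is above mine, and its ground there is “quenching dominates, and the target is almost entirely over-reacted”.
- The flasks give target for zeta, over-reacted product for epsilon and over-reacted product for theta, with target at 53.9 %, 24.7 % and 1.48 %.
- Target ends 52 percentage points lower in theta than in zeta, at 1.48 % against 53.9 %, and the difference in temperature is the main reason for that gap. Theta's target falls from 12.9 % after 3.00 h to 1.48 % after 8.00 h, a read half-life of 1.61 h, beside my 1.66 h. A theta charged with 80 mM of starting material ends with c(reagent in the reaction phase) at 0.00135 mM, so at that level the half-life is 1190 h, far longer than the run, and its target stands at 23.5 % over 1.91 % of over-reacted product.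

The rate constants were set for the occasion.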